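A direct plan would build the monomer methyl orsellinate (A1) by a Michael–Dieckmann annulation of two acyclic esters, aromatise it by bromination to the dibromide A2 and remove the bromines by hydrogenolysis.
It would then turn A1 by benzylation, methylation and forcing alkaline ester hydrolysis into protected acids such as 4-(benzyloxy)-2-methoxy-6-methylbenzoic acid (A3), and join three finished rings by two mixed-anhydride esterifications, each followed by debenzylation.
Weak step (a), the aromatisation through A2 and the debromination: a halogenation–dehalogenation detour of three steps toward a monomer that can be bought.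
Weak step (b), the protecting-group traffic (benzylations, forcing hydrolysis of di-ortho-substituted benzoates, two hydrogenolyses): about half of the steps would form no bond of the target.
Weak step (c), both depside esterifications: each would acylate a phenol with a di-ortho-substituted, electron-rich benzoic acid such as A3, the most hindered carbonyl the target offers, and the second would expose the first depside bond to acyl exchange.

**Retrosynthetic overview**
Both depside bonds would be cut not at the ester C–O bond but inside rings B and C: each phenol oxygen is first acylated by an unhindered open-chain acyl unit, and the di-ortho-substituted benzoyl ring is then built around the carbonyl already in place.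
Ring B (C1'–C6', with 2'-OMe, 4'-OH and 6'-CH3) would arise by Diels–Alder reaction and aromatisation of the but-2-ynoate ester of the 4-OH of ring A with 1,1-dimethoxy-3-(trimethylsilyloxy)buta-1,3-diene; this forms C1'–C2' and C5'–C6' and delivers the 2'-oxygen methylated and the 4'-oxygen free.
Ring C (2'',4''-dihydroxy-6''-methyl) would be made last by a biomimetic sequence: capture of an acylketene by the 4'-OH, then aldol aromatisation of the aryl 3,5,7-trioxooctanoate (ester C–O and C1''–C6'' bonds).
Ring A is bought as methyl orsellinate and the rings appear in the order A, B, C; the design needs no isolated protecting-group step, no ester hydrolysis, no halogenation of an arene and no acylation by a hindered benzoic acid.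
Key step: step 5

Assumption: methyl orsellinate, but-2-ynoic acid, 2,2,6-trimethyl-4H-1,3-dioxin-4-one and N-methoxy-N-methylacetamide are taken as commercial; the silyl ether placed on the 2-OH of ring A in step 5 is an in-flask intermediate that the work-up of the same step removes.

Step 1
Reactants: 1 acetyl chloride; 2 1,1-dichloroethene
Product: 4 4,4-dichlorobut-3-en-2-one, via 4,4,4-trichlorobutan-2-one 3 (not isolated)
Conditions: AlCl3 (1.1 equiv), CH2Cl2, 0 °C → rt; ice–water quench; steam distillation
Reagents that add atoms: none
Why: Friedel–Crafts-type acylation of the unhindered alkene by the acylium ion pair gives the β-trichloromethyl ketone, whose acidic α-hydrogen is lost together with chloride (E1cB) during the distillation to give the conjugated dichlorovinyl ketone.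

Step 2
Reactants: 4 4,4-dichlorobut-3-en-2-one
Product: 5 4,4-dimethoxybut-3-en-2-one
Conditions: NaOMe (2.2 equiv), MeOH, 0 °C → rt; distillation
Reagents that add atoms: sodium methoxide, C[O-].[Na+]
Why: Two successive addition–elimination (vinylic substitution) events at the β-carbon of this vinylogous acid chloride should replace both chlorides by methoxide, and the product, a vinylogous carbonate, resists further attack.

Step 3
Reactants: 5 4,4-dimethoxybut-3-en-2-one
Product: 6 1,1-dimethoxy-3-(trimethylsilyloxy)buta-1,3-diene
Conditions: LiN(iPr)2 (1.1 equiv), THF, −78 °C; Me3SiCl (1.2 equiv), −78 °C → rt; pentane, filtration, distillation (no aqueous work-up)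
Reagents that add atoms: chlorotrimethylsilane, C[Si](C)(C)Cl
Why: Kinetic deprotonation of the methyl ketone and O-silylation of the lithium enolate should give the silyl dienol ether, since the β,β-dimethoxy enone is a vinylogous ester and a poor Michael acceptor for the amide base.

Step 4
Reactants: 7 methyl 2,4-dihydroxy-6-methylbenzoate (methyl orsellinate, ring A); 8 but-2-ynoic acid
Product: 9 methyl 4-(but-2-ynoyloxy)-2-hydroxy-6-methylbenzoate
Conditions: DCC (1.1 equiv), 4-(dimethylamino)pyridine (5 mol %), CH2Cl2, 0 °C → rt
Reagents that add atoms: none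
Why: Steglich esterification should acylate only the free 4-OH, because the 2-OH is locked in a hydrogen bond to the ester carbonyl, and the acyl partner is an unhindered linear alkynoic acid instead of a di-ortho-substituted benzoic acid.

Step 5
Reactants: 9 methyl 4-(but-2-ynoyloxy)-2-hydroxy-6-methylbenzoate; 6 1,1-dimethoxy-3-(trimethylsilyloxy)buta-1,3-diene
Product: 12 methyl 2-hydroxy-4-[(4-hydroxy-2-methoxy-6-methylbenzoyl)oxy]-6-methylbenzoate, via aryl silyl ether 10 (not isolated), via cyclohexadiene cycloadduct 11 (not isolated)
Conditions: MeC(OSiMe3)=NSiMe3 (BSA, 1.1 equiv), toluene, rt → 60 °C; then 6 (2.0 equiv), 100 °C, sealed vessel; then 1 M HCl–THF (1:4), rt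
Reagents that add atoms: none
Why: A normal-electron-demand Diels–Alder reaction between the vinylketene acetal diene 6 (three oxygen donors, largest HOMO coefficient at its CH2 terminus) and the aryl ynoate 10 is followed by acid-induced loss of methanol and of both silyl groups; the closest known reaction type is the cycloaddition of 1,1-dimethoxy-3-silyloxybutadienes with alkynoates to give 4-hydroxy-2-methoxybenzoates. Ring B closes in an intermolecular (4+2) mode that forms C1'–C2' (α-carbon of the ynoate to the acetal carbon of 6) and C5'–C6' (methyl-bearing β-carbon to the CH2 terminus of 6). The step needs a single regiochemistry, and the matched polarisation of both partners secures it: the nucleophilic CH2 terminus attacks the β-carbon of the ynoate, so the ester carbon ends between the OMe-bearing and the CH3-bearing carbons and the silyloxy carbon ends para to it, which is the 2'-OMe/4'-OH/6'-CH3 pattern of ring B. The gem-dimethoxy carbon can aromatise only by losing methanol, so the 2'-oxygen stays methylated while the 4'-oxygen emerges as the free phenol needed for step 8, and the differentiation that costs a direct plan its protecting groups is set by the ring construction itself. No stereocentre is formed, and the aryl ester and the methyl ester of ring A are inert to the diene in the absence of a Lewis acid. Silylation of the chelated 2-OH by BSA in the flask keeps the phenol from protonating the acid-sensitive diene, and the acidic work-up removes this group again.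

Step 6
Reactants: 13 2,2,6-trimethyl-4H-1,3-dioxin-4-one; 1 acetyl chloride
Product: 14 2,2-dimethyl-6-(2-oxopropyl)-4H-1,3-dioxin-4-one
Conditions: 13 (2 equiv), LiN(SiMe3)2 (2.1 equiv), THF, −78 °C; then 1 (1 equiv), −78 °C; 1 M HCl quench
Reagents that add atoms: none
Why: γ-Deprotonation gives the lithium dienolate, which should be C-acylated at the exocyclic carbon by acetyl chloride (crossed Claisen-type acylation), the second equivalent of dienolate taking up the more acidic proton of the product and returning as recoverable 13.

Step 7
Reactants: 14 2,2-dimethyl-6-(2-oxopropyl)-4H-1,3-dioxin-4-one; 15 N-methoxy-N-methylacetamide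
Product: 16 6-(2,4-dioxopentyl)-2,2-dimethyl-4H-1,3-dioxin-4-one
Conditions: LiN(iPr)2 (3.0 equiv), THF, −78 °C; then 15 (1.2 equiv), −78 → −20 °C; 1 M HCl, 0 °C
Reagents that add atoms: none
Why: Double deprotonation should give the dianion whose terminal, methyl-derived carbanion is the more reactive site, and its acylation by the N-methoxy-N-methylamide stops at the chelated tetrahedral adduct (Weinreb ketone synthesis), which excludes over-addition.

Step 8
Reactants: 12 methyl 2-hydroxy-4-[(4-hydroxy-2-methoxy-6-methylbenzoyl)oxy]-6-methylbenzoate; 16 6-(2,4-dioxopentyl)-2,2-dimethyl-4H-1,3-dioxin-4-one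
Product: 19 methyl 4-{[4-[(2,4-dihydroxy-6-methylbenzoyl)oxy]-2-methoxy-6-methylbenzoyl]oxy}-2-hydroxy-6-methylbenzoate (target), via acylketene 17 (not isolated), via aryl 3,5,7-trioxooctanoate 18 (not isolated)
Conditions: 16 (1.2 equiv, slow addition), toluene, 110 °C; then Et3N (2 equiv), CH2Cl2, 0 °C → rt; then CF3CO2H, rt
Reagents that add atoms: none
Why: Retro-Diels–Alder loss of acetone from the dioxinone releases the acylketene, which should be captured by the free, unhindered 4'-OH of ring B (the 2-OH of ring A is chelated) to give the aryl triketo ester; amine-promoted intramolecular aldol addition of C2 to the C7 methyl ketone (six-membered ring), dehydration and enolisation then give ring C with both phenols free, a biomimetic polyketide aromatisation.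

**Compound list**
1 | acetyl chloride | CC(=O)Cl | starting material
2 | 1,1-dichloroethene | C=C(Cl)Cl | starting material
3 | 4,4,4-trichlorobutan-2-one (not isolated) | CC(=O)CC(Cl)(Cl)Cl | intermediate
4 | 4,4-dichlorobut-3-en-2-one | CC(=O)C=C(Cl)Cl | intermediate
5 | 4,4-dimethoxybut-3-en-2-one | CC(=O)C=C(OC)OC | intermediate
6 | 1,1-dimethoxy-3-(trimethylsilyloxy)buta-1,3-diene | COC(OC)=CC(=C)O[Si](C)(C)C | intermediate
7 | methyl 2,4-dihydroxy-6-methylbenzoate (methyl orsellinate) | COC(=O)c1c(C)cc(O)cc1O | starting material
8 | but-2-ynoic acid | CC#CC(=O)O | starting material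
9 | methyl 4-(but-2-ynoyloxy)-2-hydroxy-6-methylbenzoate | COC(=O)c1c(C)cc(OC(=O)C#CC)cc1O | intermediate
10 | methyl 4-(but-2-ynoyloxy)-6-methyl-2-(trimethylsilyloxy)benzoate (not isolated) | COC(=O)c1c(C)cc(OC(=O)C#CC)cc1O[Si](C)(C)C | intermediate
11 | methyl 4-{[6,6-dimethoxy-2-methyl-4-(trimethylsilyloxy)cyclohexa-1,4-diene-1-carbonyl]oxy}-6-methyl-2-(trimethylsilyloxy)benzoate (not isolated) | COC(=O)c1c(C)cc(OC(=O)C2=C(C)CC(O[Si](C)(C)C)=CC2(OC)OC)cc1O[Si](C)(C)C | intermediate
12 | methyl 2-hydroxy-4-[(4-hydroxy-2-methoxy-6-methylbenzoyl)oxy]-6-methylbenzoate | COC(=O)c1c(C)cc(OC(=O)c2c(C)cc(O)cc2OC)cc1O | intermediate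
13 | 2,2,6-trimethyl-4H-1,3-dioxin-4-one | CC1=CC(=O)OC(C)(C)O1 | starting material
14 | 2,2-dimethyl-6-(2-oxopropyl)-4H-1,3-dioxin-4-one | CC(=O)CC1=CC(=O)OC(C)(C)O1 | intermediate
15 | N-methoxy-N-methylacetamide | CC(=O)N(C)OC | starting material
16 | 6-(2,4-dioxopentyl)-2,2-dimethyl-4H-1,3-dioxin-4-one | CC(=O)CC(=O)CC1=CC(=O)OC(C)(C)O1 | intermediate
17 | 3,5,7-trioxooct-1-en-1-one (acylketene; not isolated) | CC(=O)CC(=O)CC(=O)C=C=O | intermediate
18 | methyl 2-hydroxy-4-{[2-methoxy-6-methyl-4-(3,5,7-trioxooctanoyloxy)benzoyl]oxy}-6-methylbenzoate (not isolated) | COC(=O)c1c(C)cc(OC(=O)c2c(C)cc(OC(=O)CC(=O)CC(=O)CC(C)=O)cc2OC)cc1O | intermediate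
19 | methyl 4-{[4-[(2,4-dihydroxy-6-methylbenzoyl)oxy]-2-methoxy-6-methylbenzoyl]oxy}-2-hydroxy-6-methylbenzoate (achiral) | COC(=O)c1c(C)cc(OC(=O)c2c(C)cc(OC(=O)c3c(C)cc(O)cc3O)cc2OC)cc1O | target

**Step count and risks**
Total step count: 8. Longest linear sequence: 5 steps (steps 1, 2, 3, 5, 8).

Steps most likely to fail:

Step 8. After capture of the ketene, the aryl triketo ester could lactonise to a 2-pyrone or close in the Claisen sense with expulsion of the phenoxide instead of undergoing the aldol closure; the ketene could also be trapped by its own enol before the phenol reaches it. Fallback: setting out from 12, ring C would be brought in as a finished, protected ring. For this, 7 would be benzylated twice (BnBr, K2CO3, DMF, 60 °C) to methyl 2,4-bis(benzyloxy)-6-methylbenzoate F1 and hydrolysed (KOH, DMSO–H2O, 90 °C) to 2,4-bis(benzyloxy)-6-methylbenzoic acid F2. The acid would acylate the 4'-OH of 12 through its mixed trifluoroacetic anhydride ((CF3CO)2O, toluene, 0 °C → rt) to give methyl 4-{[4-{[2,4-bis(benzyloxy)-6-methylbenzoyl]oxy}-2-methoxy-6-methylbenzoyl]oxy}-2-hydroxy-6-methylbenzoate F3, and hydrogenolysis (H2, 10% Pd/C, EtOAc) would return to the route at 19.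

Step 5. Cycloaddition at the methyl-bearing alkyne carbon could be slower than thermal or protic decomposition of the diene, or the addition could stop after the first C–C bond without ring closure. Fallback: setting out from 7, the 4-OH would be esterified with but-3-ynoic acid (DCC, cat. 4-(dimethylamino)pyridine, then Et3N), which after isomerisation should give the allenoate methyl 4-(buta-2,3-dienoyloxy)-2-hydroxy-6-methylbenzoate F4. Its far more electrophilic cumulated double bond should take up diene 6 at or below room temperature in a Mukaiyama–Michael-initiated annulation with the same regiochemistry. Acidic work-up (loss of methanol and silanol, shift of the exocyclic methylene into the ring) would return to the route at 12.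

Step 7. The dianion could be quenched by proton transfer from the amide or the product, or react at oxygen or at the internal carbon, which would leave mixtures of 14 and acylated isomers. Fallback: setting out from 13, the lithium dienolate (LiN(SiMe3)2, THF, −78 °C) would be acylated with allyl 3-chloro-3-oxopropanoate to allyl 4-(2,2-dimethyl-4-oxo-4H-1,3-dioxin-6-yl)-3-oxobutanoate F5. C-Acetylation of its doubly activated methylene with 1 (MgCl2, pyridine, CH2Cl2) would give allyl 2-acetyl-4-(2,2-dimethyl-4-oxo-4H-1,3-dioxin-6-yl)-3-oxobutanoate F6, and deallylation–decarboxylation (Pd(PPh3)4, zerovalent palladium, morpholine, THF) would return to the route at 16.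

**Further compounds**
F1 | step 8 | methyl 2,4-bis(benzyloxy)-6-methylbenzoate | COC(=O)c1c(C)cc(OCc2ccccc2)cc1OCc1ccccc1
F2 | step 8 | 2,4-bis(benzyloxy)-6-methylbenzoic acid | OC(=O)c1c(C)cc(OCc2ccccc2)cc1OCc1ccccc1
F3 | step 8 | methyl 4-{[4-{[2,4-bis(benzyloxy)-6-methylbenzoyl]oxy}-2-methoxy-6-methylbenzoyl]oxy}-2-hydroxy-6-methylbenzoate | COC(=O)c1c(C)cc(OC(=O)c2c(C)cc(OC(=O)c3c(C)cc(OCc4ccccc4)cc3OCc5ccccc5)cc2OC)cc1O
F4 | step 5 | methyl 4-(buta-2,3-dienoyloxy)-2-hydroxy-6-methylbenzoate | COC(=O)c1c(C)cc(OC(=O)C=C=C)cc1O
F5 | step 7 | allyl 4-(2,2-dimethyl-4-oxo-4H-1,3-dioxin-6-yl)-3-oxobutanoate | C=CCOC(=O)CC(=O)CC1=CC(=O)OC(C)(C)O1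
F6 | step 7 | allyl 2-acetyl-4-(2,2-dimethyl-4-oxo-4H-1,3-dioxin-6-yl)-3-oxobutanoate | C=CCOC(=O)C(C(C)=O)C(=O)CC1=CC(=O)OC(C)(C)O1
A1 | direct plan | methyl 2,4-dihydroxy-6-methylbenzoate (methyl orsellinate) | COC(=O)c1c(C)cc(O)cc1O
A2 | direct plan | methyl 3,5-dibromo-2,4-dihydroxy-6-methylbenzoate | COC(=O)c1c(C)c(Br)c(O)c(Br)c1O
A3 | direct plan | 4-(benzyloxy)-2-methoxy-6-methylbenzoic acid | OC(=O)c1c(C)cc(OCc2ccccc2)cc1OC
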